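**Plan**
1. Retrosynthesis leads to (−)-caryophyllene oxide 1 and vanillic acid 2. The ester C1–O–acyl bond is cut first, the 10Z alkene is traced to its 10E isomer, the 3E alkene to a trans-oxirane, and the C7–C10 bond is re-formed to give the cyclobutane of 1.
2. Forward: both rings come with 1. C1 is hydroxylated and its configuration corrected through the enone. Hydrogen-atom transfer to the methylene and scission of C7–C10 then merge the cyclobutane and the nine-membered ring into the eleven-membered ring, the only ring-forming event. Deoxygenation, inversion of the C10=C11 geometry, acylation and desilylation follow.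
3. Stereochemistry: C1 (R) comes from a reagent-controlled CBS reduction, 3E from the trans-oxirane of 1 by stereospecific deoxygenation, and 10Z from stereospecific inversion of the 10E alkene that the trans-fused bicycle should deliver. The two ring-fusion centres of 1 are consumed.
4. Enabling feature: ring atoms C7–C8(gem-dimethyl)–C9–C10 together with the methyl-bearing C11 are a dimethylcyclobutane carrying an exocyclic methylene whose C7–C10 bond has been cut, so the ring C1–C11 is the nine-membered ring of the caryophyllane bicycle enlarged by C8 and C9.

Key step: step 4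

Remark (numbering): atom numbers are those of the target ring throughout: C1 (oxygen-bearing), C2, C3=C4 (methyl on C4), C5–C7, C8 (gem-dimethyl), C9, C10=C11 (methyl on C11). In the bicyclic compounds 1 and 3–5 the cyclobutane is C7–C8–C9–C10, the oxirane spans C3–C4 and the methylene sits on C11.
Remark (chemistry): in the trans-fused bicycle the C7–C10 bond can align with the C11 radical orbital only in the rotamer that holds C1 next to the C10 hydrogen. The scission is therefore planned to give the ring-trans (10E) alkene, and the 10Z geometry of the target is installed afterwards by stereospecific inversion (steps 6 and 7). This assignment rests on conformational reasoning only and has not been modelled.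

Step 1
Reactants: 1 (−)-caryophyllene oxide
Product: 3 1-hydroxycaryophyllene oxide (both C1 epimers)
Conditions: SeO2 (0.3 equiv), t-BuOOH (3 equiv, in decane), CH2Cl2, 0 °C to rt
Reagents that add atoms: tert-butyl hydroperoxide, CC(C)(C)OO; selenium dioxide, O=[Se]=O (relays the oxygen atom)
Why: Selenium dioxide allylic hydroxylation (ene reaction followed by [2,3]-sigmatropic shift, the catalytic hydroperoxide variant of the Riley oxidation) should take place on the ring CH2 flanking the exocyclic methylene, because the only other allylic hydrogen sits on the ring-fusion carbon C10 where the ene step would have to build a strained cyclobutylidene; the configuration of the new carbinol is not relied on and is erased in step 2.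

Step 2
Reactants: 3 1-hydroxycaryophyllene oxide (both C1 epimers)
Product: 4 1-oxocaryophyllene oxide
Conditions: Dess–Martin periodinane, NaHCO3, CH2Cl2, 0 °C to rt
Reagents that add atoms: none
Why: Dess–Martin oxidation under bicarbonate buffering should convert both carbinol epimers into one α-methylene ketone without acid that could open the trisubstituted oxirane.

Step 3
Reactants: 4 1-oxocaryophyllene oxide
Product: 5 (1R)-1-hydroxycaryophyllene oxide
Conditions: (S)-1-methyl-3,3-diphenyltetrahydro-1H,3H-pyrrolo[1,2-c][1,3,2]oxazaborole (0.2 equiv), catecholborane, toluene, −78 °C; aq. NaOH work-up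
Reagents that add atoms: none
Why: Corey–Bakshi–Shibata reduction, in which the alkenyl side of the ketone acts as the large group, so that the (S)-oxazaborolidine should deliver hydride to the face giving the (1R)-carbinol by reagent control, while catecholborane at −78 °C spares the methylene (no hydroboration) and the oxirane.

Step 4
Reactants: 5 (1R)-1-hydroxycaryophyllene oxide
Product: 6 (1R,3R,4R,10E)-3,4-epoxy-4,8,8,11-tetramethylcycloundec-10-en-1-ol
Conditions: Fe(acac)3 (0.3 equiv), PhSiH3 (2.5 equiv, slow addition), degassed EtOH (0.01 M), 40 °C
Reagents that add atoms: none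
Why: Proposed new method: hydrogen-atom transfer from the iron hydride formed from Fe(acac)3 and PhSiH3 to the terminal carbon of the 1,1-disubstituted alkene gives the tertiary C11 radical, which undergoes cyclobutylcarbinyl β-scission of the ring-fusion bond C7–C10 to form the C10=C11 alkene and a secondary C7 radical that is then reduced (capture by iron and protonolysis by ethanol, or a second hydrogen-atom transfer); the closest known reaction type is the hydrogen-atom-transfer-initiated radical ring opening (retro-cycloisomerisation) of pinene-type methylenecyclobutanes, here run with reductive termination and as a nine-to-eleven ring expansion. The eleven-membered ring is not closed by a cyclisation but arises by ring expansion when the zero-atom bridge of the bicyclo[7.2.0] system is cut (the reverse of a 4-exo-trig closure). No stereocentre is created (C7 and C10 lose theirs, C1, C3 and C4 are spectators), and the alkene geometry is controlled by the trans ring fusion: only the rotamer with C1 next to the C10 hydrogen lets the C7–C10 bond overlap with the radical orbital without stretching the nine-membered ring, which places C1 and C9 trans (10E). The step needs hydrogen-atom transfer to the methylene only (it is the sole 1,1-disubstituted alkene, and the C3–C4 alkene is masked as the oxirane, which also excludes transannular radical addition), scission of C7–C10 rather than C9–C10 (secondary instead of primary radical, release of about 26 kcal/mol of cyclobutane strain), and scission faster than reduction of the tertiary radical, which high dilution, slow silane addition and gentle warming should favour.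

Step 5
Reactants: 6 (1R,3R,4R,10E)-3,4-epoxy-4,8,8,11-tetramethylcycloundec-10-en-1-ol
Product: 7 (1R,3E,10E)-4,8,8,11-tetramethylcycloundeca-3,10-dien-1-ol
Conditions: WCl6 (4 equiv), n-BuLi (8 equiv), THF, −78 °C to rt; then 6, rt
Reagents that add atoms: none
Why: Sharpless deoxygenation with the low-valent tungsten chloride made from WCl6 and n-BuLi should remove the oxirane oxygen with retention, so that the trans-oxirane gives the 3E alkene; excess reagent is used because the free hydroxyl binds part of it as its alkoxide.

Step 6
Reactants: 7 (1R,3E,10E)-4,8,8,11-tetramethylcycloundeca-3,10-dien-1-ol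
Product: 8 (1R,3E)-10,11-epoxy-4,8,8,11-tetramethylcycloundec-3-en-1-ol (trans-oxirane: C9 and C1 on opposite faces; erythro to the C1 hydroxyl)
Conditions: VO(acac)2 (5 mol%), t-BuOOH (1.1 equiv), CH2Cl2, 0 °C
Reagents that add atoms: tert-butyl hydroperoxide, CC(C)(C)OO
Why: Vanadium-catalysed hydroxyl-directed epoxidation (Sharpless–Michaelson) should oxidise the allylic C10=C11 alkene much faster than the merely homoallylic C3=C4 alkene, the oxygen being delivered within the vanadate ester (erythro isomer expected from allylic 1,2-strain); only the trans relationship of C9 and C1 on the oxirane, inherited from the E alkene, matters for step 7, which erases both new stereocentres.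

Step 7
Reactants: 8 (1R,3E)-10,11-epoxy-4,8,8,11-tetramethylcycloundec-3-en-1-ol
Product: 11 (1R,3E,10Z)-4,8,8,11-tetramethylcycloundeca-3,10-dien-1-ol, via hydroxy phosphine 9 (not isolated), via phosphonium betaine 10 (not isolated)
Conditions: LiPPh2 (3 equiv), THF, 0 °C to 40 °C; then MeI (6 equiv), rt
Reagents that add atoms: none
Why: Alkene inversion by the phosphide/methyl iodide sequence (Vedejs–Fuchs): diphenylphosphide should open the oxirane by SN2 attack with inversion at the less substituted C10, P-methylation gives the betaine, and its Wittig-type syn-cycloreversion expels methyldiphenylphosphine oxide, so that anti-opening plus syn-elimination turns the 10E into the 10Z geometry while C1 and the 3E alkene are untouched.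

Step 8
Reactants: 2 vanillic acid
Product: 13 4-(tert-butyldimethylsilyloxy)-3-methoxybenzoic acid, via bis-silylated acid 12 (not isolated)
Conditions: TBSCl (2.5 equiv), imidazole, DMF, rt; then AcOH–THF–H2O (3:1:1), rt
Reagents that add atoms: tert-butyldimethylsilyl chloride, CC(C)(C)[Si](C)(C)Cl
Why: Silylation of phenol and carboxyl with the silyl chloride and imidazole, followed by mild aqueous acid that hydrolyses the far more labile silyl ester and leaves the aryl silyl ether.

Step 9
Reactants: 13 4-(tert-butyldimethylsilyloxy)-3-methoxybenzoic acid
Product: 14 4-(tert-butyldimethylsilyloxy)-3-methoxybenzoyl chloride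
Conditions: (COCl)2, N,N-dimethylformamide (cat.), CH2Cl2, 0 °C to rt; evaporation
Reagents that add atoms: oxalyl chloride, ClC(=O)C(=O)Cl
Why: Acid chloride formation through the Vilsmeier-type chloroiminium species; the aryl silyl ether should tolerate these anhydrous conditions and the volatile by-products leave on evaporation.

Step 10
Reactants: 11 (1R,3E,10Z)-4,8,8,11-tetramethylcycloundeca-3,10-dien-1-ol; 14 4-(tert-butyldimethylsilyloxy)-3-methoxybenzoyl chloride
Product: 15 (1R,3E,10Z)-4,8,8,11-tetramethylcycloundeca-3,10-dien-1-yl 4-(tert-butyldimethylsilyloxy)-3-methoxybenzoate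
Conditions: Et3N, 4-(dimethylamino)pyridine (0.2 equiv), CH2Cl2, 0 °C to rt
Reagents that add atoms: none
Why: 4-(Dimethylamino)pyridine-catalysed acylation (nucleophilic catalysis through the N-acylpyridinium ion) of the secondary allylic alcohol forms the acyl–oxygen bond without touching the C1–O bond, so the (1R) configuration is retained.

Step 11
Reactants: 15 (1R,3E,10Z)-4,8,8,11-tetramethylcycloundeca-3,10-dien-1-yl 4-(tert-butyldimethylsilyloxy)-3-methoxybenzoate
Product: 16 (1R,3E,10Z)-4,8,8,11-tetramethylcycloundeca-3,10-dien-1-yl 4-hydroxy-3-methoxybenzoate
Conditions: Bu4NF, AcOH, THF, 0 °C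
Reagents that add atoms: none
Why: Fluoride-mediated desilylation of the aryl silyl ether, buffered with acetic acid so that the phenoxide is protonated as it forms and the allylic aryl ester and both alkene geometries stay intact.

**Compound list**
1 | (−)-caryophyllene oxide, (1R,4R,6R,10S)-4,12,12-trimethyl-9-methylidene-5-oxatricyclo[8.2.0.0(4,6)]dodecane | C[C@@]12CC[C@@H]3[C@H](CC3(C)C)C(=C)CC[C@H]1O2 | starting material
2 | vanillic acid (4-hydroxy-3-methoxybenzoic acid) | COc1cc(C(=O)O)ccc1O | starting material
3 | 1-hydroxycaryophyllene oxide, both C1 epimers (hydroxyl on the ring CH2 next to the methylene; other centres as in 1) | C[C@@]12CC[C@@H]3[C@H](CC3(C)C)C(=C)C(O)C[C@H]1O2 | intermediate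
4 | 1-oxocaryophyllene oxide (α-methylene ketone; centres as in 1) | C[C@@]12CC[C@@H]3[C@H](CC3(C)C)C(=C)C(=O)C[C@H]1O2 | intermediate
5 | (1R)-1-hydroxycaryophyllene oxide (other centres as in 1) | C[C@@]12CC[C@@H]3[C@H](CC3(C)C)C(=C)[C@H](O)C[C@H]1O2 | intermediate
6 | (1R,3R,4R,10E)-3,4-epoxy-4,8,8,11-tetramethylcycloundec-10-en-1-ol | C[C@@]12CCCC(C)(C)C/C=C(C)/[C@H](O)C[C@H]1O2 | intermediate
7 | (1R,3E,10E)-4,8,8,11-tetramethylcycloundeca-3,10-dien-1-ol | O[C@@H]1C/C=C(\C)CCCC(C)(C)C/C=C/1C | intermediate
8 | (1R,3E)-10,11-epoxy-4,8,8,11-tetramethylcycloundec-3-en-1-ol, trans-oxirane, erythro to the C1 hydroxyl | O[C@@H]1C/C=C(\C)CCCC(C)(C)C[C@H]2O[C@]12C | intermediate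
9 | hydroxy phosphine: (1R,3E)-10-(diphenylphosphanyl)-4,8,8,11-tetramethylcycloundec-3-ene-1,11-diol, C10 inverted relative to 8 (present as lithium alkoxide) | O[C@@H]1C/C=C(\C)CCCC(C)(C)C[C@H](P(c2ccccc2)c2ccccc2)[C@]1(C)O | intermediate
10 | phosphonium betaine: P-methylated 9 with the C11 alkoxide | O[C@@H]1C/C=C(\C)CCCC(C)(C)C[C@H]([P+](C)(c2ccccc2)c2ccccc2)[C@]1(C)[O-] | intermediate
11 | (1R,3E,10Z)-4,8,8,11-tetramethylcycloundeca-3,10-dien-1-ol | O[C@@H]1C/C=C(\C)CCCC(C)(C)C/C=C\1C | intermediate
12 | tert-butyldimethylsilyl 4-(tert-butyldimethylsilyloxy)-3-methoxybenzoate | COc1cc(C(=O)O[Si](C)(C)C(C)(C)C)ccc1O[Si](C)(C)C(C)(C)C | intermediate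
13 | 4-(tert-butyldimethylsilyloxy)-3-methoxybenzoic acid | COc1cc(C(=O)O)ccc1O[Si](C)(C)C(C)(C)C | intermediate
14 | 4-(tert-butyldimethylsilyloxy)-3-methoxybenzoyl chloride | COc1cc(C(=O)Cl)ccc1O[Si](C)(C)C(C)(C)C | intermediate
15 | (1R,3E,10Z)-4,8,8,11-tetramethylcycloundeca-3,10-dien-1-yl 4-(tert-butyldimethylsilyloxy)-3-methoxybenzoate | COc1cc(C(=O)O[C@@H]2C/C=C(\C)CCCC(C)(C)C/C=C\2C)ccc1O[Si](C)(C)C(C)(C)C | intermediate
16 | (1R,3E,10Z)-4,8,8,11-tetramethylcycloundeca-3,10-dien-1-yl 4-hydroxy-3-methoxybenzoate | COc1cc(C(=O)O[C@@H]2C/C=C(\C)CCCC(C)(C)C/C=C\2C)ccc1O | target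

**Step count**
Total: 11 steps. Longest linear sequence: 9 steps (steps 1–7, 10 and 11).

**Steps most likely to fail**

Step 4 (the one unprecedented step). The tertiary C11 radical may be quenched before it fragments, which would amount to plain hydrogenation of the methylene. Further hydrogen-atom transfer to the new trisubstituted alkene and ethanolysis of the oxirane at the iron centre are also possible. The fallback uses known chemistry and sets out from 5. The scission would be run in its established redox-neutral form, the cobalt-salen-catalysed hydrogen-atom-transfer retro-cycloisomerisation of strained rings: chloro[N,N'-bis(3,5-di-tert-butylsalicylidene)-1,2-cyclohexanediaminato]cobalt (a few mol%) and PhSiH3 (a few mol%) in benzene at rt. There the ring-opened C7 radical gives up a hydrogen atom from C6 to divalent cobalt. This should give (1R,3R,4R,6E,10E)-3,4-epoxy-4,8,8,11-tetramethylcycloundeca-6,10-dien-1-ol F1, with no reductant present to over-reduce it. Diimide (from 2-nitrobenzenesulfonyl hydrazide and Et3N) would then saturate the 1,2-disubstituted C6=C7 alkene in preference to the trisubstituted one, and the route is rejoined at 6.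

Step 7. Opening of the hindered oxirane may be slow or misdirected: the phosphide can act as a base, and the oxirane can migrate toward C1 through the neighbouring alkoxide. The betaine may also break down non-stereospecifically. The fallback sets out from 8. Dimethylphenylsilyllithium (THF, −78 to 0 °C) would open the oxirane at C10 with inversion to the β-hydroxysilane (1R,3E)-10-[dimethyl(phenyl)silyl]-4,8,8,11-tetramethylcycloundec-3-ene-1,11-diol F2, which can be isolated and purified. KH in THF would then bring about the stereospecific syn-elimination of the Peterson reaction, and the route is rejoined at 11.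

Step 5. The allylic alkoxide may capture the tungsten reagent with cleavage of the C1–O bond. Chloride opening of the oxirane and stepwise C–O cleavage with erosion of the 3E geometry are further risks. The fallback sets out from 6, keeps the tungsten reagent away from any free hydroxyl, and merges the geometric inversion into the deoxygenation.
- Silylation (TBSCl, imidazole) would give the tert-butyldimethylsilyl ether of 6 F3.
- OsO4 (cat.) with N-methylmorpholine N-oxide would add two hydroxyls syn to the only alkene to give the 10,11-diol F4. Either face serves.
- MsCl and Et3N would sulfonylate the secondary C10 hydroxyl selectively to the 10-methanesulfonate F5.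
- K2CO3 in MeOH would close the tertiary C11 alkoxide onto C10 with inversion to the bis-oxirane F6, whose new oxirane has C9 and C1 on the same face.
- WCl6/n-BuLi would then remove both oxirane oxygens with retention (3E from the trans-oxirane, 10Z from the new cis-type oxirane) to the tert-butyldimethylsilyl ether of 11 F7.
- Bu4NF would return the route to 11, so steps 5–7 are replaced.

**Further compounds**
F1 | step 4 | (1R,3R,4R,6E,10E)-3,4-epoxy-4,8,8,11-tetramethylcycloundeca-6,10-dien-1-ol | C[C@@]12C/C=C/C(C)(C)C/C=C(C)/[C@H](O)C[C@H]1O2
F2 | step 7 | (1R,3E)-10-[dimethyl(phenyl)silyl]-4,8,8,11-tetramethylcycloundec-3-ene-1,11-diol (C10 inverted relative to 8) | O[C@@H]1C/C=C(\C)CCCC(C)(C)C[C@H]([Si](C)(C)c2ccccc2)[C@]1(C)O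
F3 | step 5 | tert-butyldimethylsilyl ether of 6 | C[C@@]12CCCC(C)(C)C/C=C(C)/[C@H](O[Si](C)(C)C(C)(C)C)C[C@H]1O2
F4 | step 5 | 10,11-diol from syn-dihydroxylation of F3 (one face drawn) | C[C@@]12CCCC(C)(C)C[C@H](O)[C@@](C)(O)[C@H](O[Si](C)(C)C(C)(C)C)C[C@H]1O2
F5 | step 5 | 10-methanesulfonate of F4 | C[C@@]12CCCC(C)(C)C[C@H](OS(C)(=O)=O)[C@@](C)(O)[C@H](O[Si](C)(C)C(C)(C)C)C[C@H]1O2
F6 | step 5 | 3,4:10,11-bis-oxirane silyl ether (10,11-oxirane with C9 and C1 cis) | C[C@@]12CCCC(C)(C)C[C@H]3O[C@@]3(C)[C@H](O[Si](C)(C)C(C)(C)C)C[C@H]1O2
F7 | step 5 | tert-butyldimethylsilyl ether of 11 | CC(C)(C)[Si](C)(C)O[C@@H]1C/C=C(\C)CCCC(C)(C)C/C=C\1C
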